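**Plan**
Retrosynthesis: remove the silyl groups on O5 and O7. Cut C2–C3 of ring C (carbene C–H insertion) back to an ortho-benzyloxy α-diazoacetophenone. Cut O1–CH2 (Mitsunobu), then C8–prenyl (phenolate C-alkylation) and the ring B aryl–CH2CH2 bond (Negishi).
Forward: the ring B benzyl alcohol (2 steps) and the ring A phenol (2 steps) are joined through O1. The acetyl CH3 becomes CHN2, ring C is closed last, and the silyl groups are removed.
Enabling feature: C2 is both benzylic to the para-methoxy ring B and α to O1. In the open form, O1–CH2–ring B is therefore a p-methoxybenzyl-type ether with a hydridic C–H six atoms from C3. Atom five of that chain is O1, which bears no hydrogen, so only the six-membered ring can form.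
The oxygen that carries the benzyl group fixes 8-prenyl against 6-prenyl before ring closure, so no chalcone regiochemistry problem arises.
Stereochemistry: the single centre C2 (S) is set in the key step by a chiral dirhodium catalyst that chooses between the two enantiotopic benzylic hydrogens. Only neutral or buffered conditions follow.

Key step: step 7

Assumption: the sense of induction of the prolinate catalyst on 12 cannot be fixed in advance. The route is written for the antipode that inserts into the pro-S hydrogen; both antipodes of the catalyst are commercial.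

Step 1
Reactants: 1 4-bromo-2-methylbut-1-ene; 2 3-bromo-4-methoxybenzaldehyde
Product: 4 4-methoxy-3-(3-methylbut-3-enyl)benzaldehyde, via (3-methylbut-3-enyl)zinc bromide 3 (not isolated)
Conditions: Zn dust, LiCl, THF, 40 °C; then 2, Pd(OAc)2 (2 mol %), SPhos (4 mol %), THF, 23 °C
Reagents that add atoms: zinc, [Zn] (held only in 3)
Why: LiCl-assisted zinc insertion gives a homoallylic alkylzinc that tolerates the aldehyde, and Negishi coupling on a zerovalent palladium–SPhos catalyst joins it to the aryl bromide faster than β-hydride elimination.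

Step 2
Reactants: 4 4-methoxy-3-(3-methylbut-3-enyl)benzaldehyde
Product: 5 [4-methoxy-3-(3-methylbut-3-enyl)phenyl]methanol
Conditions: NaBH4, MeOH, 0 °C; aqueous work-up
Reagents that add atoms: none
Why: Borohydride reduction of an aromatic aldehyde is chemoselective and leaves the 1,1-disubstituted alkene untouched.

Step 3
Reactants: 6 1-(2,4,6-trihydroxyphenyl)ethanone; 7 1-bromo-3-methylbut-2-ene
Product: 8 1-[2,4,6-trihydroxy-3-(3-methylbut-2-enyl)phenyl]ethanone
Conditions: KOH (1.0 equiv), 7 (0.9 equiv), MeOH/H2O, 0 °C to 23 °C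
Reagents that add atoms: none
Why: C-alkylation of the ambident phloroglucinol phenolate in protic medium, where hydrogen bonding shields the oxygens, puts the prenyl group on one of the two equivalent free ring carbons, and a deficit of 7 limits double alkylation.

Step 4
Reactants: 8 1-[2,4,6-trihydroxy-3-(3-methylbut-2-enyl)phenyl]ethanone
Product: 9 1-[2-hydroxy-3-(3-methylbut-2-enyl)-4,6-bis(triisopropylsilyloxy)phenyl]ethanone
Conditions: TIPSCl (2.1 equiv), imidazole, DMF, 0 °C to 23 °C
Reagents that add atoms: chlorotriisopropylsilane, CC(C)[Si](Cl)(C(C)C)C(C)C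
Why: Silylation with a bulky chloride should take the unchelated 4-OH and the less hindered ortho 6-OH, while the 2-OH, squeezed between acetyl and prenyl, keeps the hydrogen bond to C=O and stays free.

Step 5
Reactants: 9 1-[2-hydroxy-3-(3-methylbut-2-enyl)-4,6-bis(triisopropylsilyloxy)phenyl]ethanone; 5 [4-methoxy-3-(3-methylbut-3-enyl)phenyl]methanol
Product: 10 1-[2-{[4-methoxy-3-(3-methylbut-3-enyl)phenyl]methoxy}-3-(3-methylbut-2-enyl)-4,6-bis(triisopropylsilyloxy)phenyl]ethanone
Conditions: PPh3, DIAD, THF, 0 °C to 23 °C, high concentration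
Reagents that add atoms: none
Why: Mitsunobu etherification displaces the primary benzylic alkoxyphosphonium ion with the only free phenol under neutral conditions that spare the aryl silyl ethers, and it fixes O1 next to the prenyl-bearing carbon.

Step 6
Reactants: 10 1-[2-{[4-methoxy-3-(3-methylbut-3-enyl)phenyl]methoxy}-3-(3-methylbut-2-enyl)-4,6-bis(triisopropylsilyloxy)phenyl]ethanone
Product: 12 2-diazo-1-[2-{[4-methoxy-3-(3-methylbut-3-enyl)phenyl]methoxy}-3-(3-methylbut-2-enyl)-4,6-bis(triisopropylsilyloxy)phenyl]ethanone, via trifluoroacetyl diketone 11 (not isolated)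
Conditions: LiHMDS, THF, −78 °C; CF3CO2CH2CF3, −78 °C; 5% aq HCl quench; then p-ABSA, Et3N, MeCN/THF, 23 °C
Reagents that add atoms: 2,2,2-trifluoroethyl trifluoroacetate, FC(F)(F)COC(=O)C(F)(F)F (held only in 11); 4-acetamidobenzenesulfonyl azide, CC(=O)Nc1ccc(cc1)S(=O)(=O)N=[N+]=[N-]
Why: Claisen trifluoroacetylation of the kinetic lithium enolate activates the methyl ketone for a detrifluoroacetylative Regitz diazo transfer, in which the trifluoroacetyl group leaves on the sulfonamide nitrogen.

Step 7
Reactants: 12 2-diazo-1-[2-{[4-methoxy-3-(3-methylbut-3-enyl)phenyl]methoxy}-3-(3-methylbut-2-enyl)-4,6-bis(triisopropylsilyloxy)phenyl]ethanone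
Product: 13 (2S)-2-[4-methoxy-3-(3-methylbut-3-enyl)phenyl]-8-(3-methylbut-2-enyl)-5,7-bis(triisopropylsilyloxy)chroman-4-one
Conditions: Rh2(DOSP)4, tetrakis[N-(4-dodecylbenzenesulfonyl)prolinato]dirhodium (1 mol %, whichever enantiomer delivers 2S), degassed hexanes, 23 °C, 12 added by syringe pump over 6 h (final 0.005 M)
Reagents that add atoms: none
Why: The catalyst expels N2 from 12 to give an electrophilic acyl rhodium carbene at C3, which inserts into one C–H bond of the O1–CH2–ring B unit through a concerted, asynchronous three-centre transition state with hydride-transfer character, so C2–C3 forms and ring C closes in one neutral event. The closest known reaction type is the enantioselective cyclisation of ortho-alkoxyaryl and ortho-benzyloxyaryl α-diazoketones to chroman-4-ones with chiral dirhodium N-arylsulfonylprolinates, supported by rhodium carbene insertion into aryl benzyl ether C–H bonds. Ring C closes as a 1,6-insertion through a chair-like six-membered arrangement with ring B pseudo-equatorial, and a five-membered insertion is excluded because the fifth atom of the chain is O1. C2 is the only new stereocentre and is controlled by the chiral ligand sphere, which distinguishes the two enantiotopic benzylic hydrogens, so insertion into the pro-S C–H with retention gives 2S. The step needs C–H insertion to outrun oxonium ylide formation at O1 with [1,2]-shift, attack at the other ortho oxygen, Buchner addition and cyclopropanation. The substrate helps in these ways: the para-methoxy group makes the C–H hydridic, O1 is a weak and reversible donor in hexanes (where the two TIPS groups keep 12 soluble and a zwitterion is poorly stabilised), the O5 silyl ether has a non-basic oxygen and no C–H within six atoms, the C8 prenyl group is meta to the acyl carbon and cannot reach, and the ring B alkene could react only by macrocyclisation or intermolecularly, which dilution suppresses.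

Step 8
Reactants: 13 (2S)-2-[4-methoxy-3-(3-methylbut-3-enyl)phenyl]-8-(3-methylbut-2-enyl)-5,7-bis(triisopropylsilyloxy)chroman-4-one
Product: 14 (2S)-5,7-dihydroxy-2-[4-methoxy-3-(3-methylbut-3-enyl)phenyl]-8-(3-methylbut-2-enyl)chroman-4-one
Conditions: TBAF (2.2 equiv), AcOH (2.5 equiv), THF, 0 °C
Reagents that add atoms: none
Why: Fluoride cleaves aryl silyl ethers rapidly, and the acetic acid buffer keeps the phenols protonated, so the retro-oxa-Michael opening of ring C that would racemise C2 is not triggered and both alkenes are untouched.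

**Compound list**
1 | 4-bromo-2-methylbut-1-ene | C=C(C)CCBr | starting material
2 | 3-bromo-4-methoxybenzaldehyde | COc1ccc(C=O)cc1Br | starting material
3 | (3-methylbut-3-enyl)zinc bromide | C=C(C)CC[Zn]Br | intermediate
4 | 4-methoxy-3-(3-methylbut-3-enyl)benzaldehyde | C=C(C)CCc1cc(C=O)ccc1OC | intermediate
5 | [4-methoxy-3-(3-methylbut-3-enyl)phenyl]methanol | C=C(C)CCc1cc(CO)ccc1OC | intermediate
6 | 1-(2,4,6-trihydroxyphenyl)ethanone (phloroacetophenone) | CC(=O)c1c(O)cc(O)cc1O | starting material
7 | 1-bromo-3-methylbut-2-ene (prenyl bromide) | CC(C)=CCBr | starting material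
8 | 1-[2,4,6-trihydroxy-3-(3-methylbut-2-enyl)phenyl]ethanone | CC(=O)c1c(O)cc(O)c(CC=C(C)C)c1O | intermediate
9 | 1-[2-hydroxy-3-(3-methylbut-2-enyl)-4,6-bis(triisopropylsilyloxy)phenyl]ethanone | CC(=O)c1c(O)c(CC=C(C)C)c(O[Si](C(C)C)(C(C)C)C(C)C)cc1O[Si](C(C)C)(C(C)C)C(C)C | intermediate
10 | 1-[2-{[4-methoxy-3-(3-methylbut-3-enyl)phenyl]methoxy}-3-(3-methylbut-2-enyl)-4,6-bis(triisopropylsilyloxy)phenyl]ethanone | CC(=O)c1c(OCc2ccc(OC)c(CCC(C)=C)c2)c(CC=C(C)C)c(O[Si](C(C)C)(C(C)C)C(C)C)cc1O[Si](C(C)C)(C(C)C)C(C)C | intermediate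
11 | 4,4,4-trifluoro-1-aryl-butane-1,3-dione, aryl group as in 10 | O=C(CC(=O)C(F)(F)F)c1c(OCc2ccc(OC)c(CCC(C)=C)c2)c(CC=C(C)C)c(O[Si](C(C)C)(C(C)C)C(C)C)cc1O[Si](C(C)C)(C(C)C)C(C)C | intermediate
12 | 2-diazo-1-aryl-ethanone, aryl group as in 10 | [N-]=[N+]=CC(=O)c1c(OCc2ccc(OC)c(CCC(C)=C)c2)c(CC=C(C)C)c(O[Si](C(C)C)(C(C)C)C(C)C)cc1O[Si](C(C)C)(C(C)C)C(C)C | intermediate
13 | (2S)-2-[4-methoxy-3-(3-methylbut-3-enyl)phenyl]-8-(3-methylbut-2-enyl)-5,7-bis(triisopropylsilyloxy)chroman-4-one | C=C(C)CCc1cc([C@@H]2CC(=O)c3c(O[Si](C(C)C)(C(C)C)C(C)C)cc(O[Si](C(C)C)(C(C)C)C(C)C)c(CC=C(C)C)c3O2)ccc1OC | intermediate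
14 | (2S)-5,7-dihydroxy-2-[4-methoxy-3-(3-methylbut-3-enyl)phenyl]-8-(3-methylbut-2-enyl)chroman-4-one (CNP0286775.1) | C=C(C)CCc1cc([C@@H]2CC(=O)c3c(O)cc(O)c(CC=C(C)C)c3O2)ccc1OC | target

Total step count: 8. Longest linear sequence: 6 (steps 3, 4, 5, 6, 7, 8 from 6; the branch 1, 2, 5, 6, 7, 8 has the same length).

**Steps most likely to fail**

Step 7. The carbene may be intercepted by the lone pair of O1, giving ylide formation followed by [1,2]-migration of the benzyl group. The catalyst may also discriminate poorly between the two enantiotopic hydrogens.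
- The fallback closes ring C at O1–C2 and takes the configuration from a resolution. It sets out from 9 and 4.
- A pyrrolidine-mediated Claisen–Schmidt condensation (EtOH, 60 °C) should give the (E)-2'-hydroxychalcone F1.
- Its only free phenol then adds in an oxa-Michael sense (NaOAc, EtOH, reflux) to give the racemic bis-silyl flavanone F2.
- Kinetic resolution by asymmetric transfer hydrogenation follows (Cp*RhCl[(R,R)-TsDPEN] or its antipode, whichever consumes the 2R ketone; HCO2H/Et3N, EtOAc). It should reduce the 2R ketone to the (2R,4R)-cis-flavan-4-ol F3 and leave the 2S ketone, which is 13, where the route is rejoined.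

Step 6. The lithium enolate may take the neighbouring silyl group from O6 (oxygen-to-oxygen silyl migration), or acylation of the hindered ketone may stall.
- The fallback avoids a free enolate and sets out from 10.
- Soft enolisation (TMSOTf, Et3N, CH2Cl2, 0 °C) gives the trimethylsilyl enol ether F4.
- NBS (THF, −78 °C) converts this to the α-bromoketone F5.
- N,N'-ditosylhydrazine and DBU (THF, 0 °C) displace bromide and lose two sulfinate groups to give 12, where the route is rejoined.

Step 4. Silylation may not distinguish the two ortho hydroxyl groups, which would scramble the later 8-prenyl against 6-prenyl assignment.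
- The fallback makes the choice by symmetry and sets out from 6.
- Bis-silylation of the still symmetric ketone (TIPSCl, imidazole, DMF) gives the 2-hydroxy-4,6-bis(triisopropylsilyloxy)acetophenone F6.
- O-alkylation with 7 (K2CO3, acetone) gives the aryl prenyl ether F7.
- A clay-promoted [1,3]-shift (montmorillonite K10, CH2Cl2, 0 °C) moves the prenyl group to the only free ortho carbon to give 9, where the route is rejoined.

**Further compounds**
F1 | step 7 | (E)-1-[2-hydroxy-3-(3-methylbut-2-enyl)-4,6-bis(triisopropylsilyloxy)phenyl]-3-[4-methoxy-3-(3-methylbut-3-enyl)phenyl]prop-2-en-1-one | C=C(C)CCc1cc(/C=C/C(=O)c2c(O)c(CC=C(C)C)c(O[Si](C(C)C)(C(C)C)C(C)C)cc2O[Si](C(C)C)(C(C)C)C(C)C)ccc1OC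
F2 | step 7 | racemic 2-[4-methoxy-3-(3-methylbut-3-enyl)phenyl]-8-(3-methylbut-2-enyl)-5,7-bis(triisopropylsilyloxy)chroman-4-one | C=C(C)CCc1cc(C2CC(=O)c3c(O[Si](C(C)C)(C(C)C)C(C)C)cc(O[Si](C(C)C)(C(C)C)C(C)C)c(CC=C(C)C)c3O2)ccc1OC
F3 | step 7 | (2R,4R)-2-[4-methoxy-3-(3-methylbut-3-enyl)phenyl]-8-(3-methylbut-2-enyl)-5,7-bis(triisopropylsilyloxy)chroman-4-ol | C=C(C)CCc1cc([C@H]2C[C@@H](O)c3c(O[Si](C(C)C)(C(C)C)C(C)C)cc(O[Si](C(C)C)(C(C)C)C(C)C)c(CC=C(C)C)c3O2)ccc1OC
F4 | step 6 | trimethylsilyl enol ether of 10 | C=C(O[Si](C)(C)C)c1c(OCc2ccc(OC)c(CCC(C)=C)c2)c(CC=C(C)C)c(O[Si](C(C)C)(C(C)C)C(C)C)cc1O[Si](C(C)C)(C(C)C)C(C)C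
F5 | step 6 | 2-bromo-1-aryl-ethanone, aryl group as in 10 | BrCC(=O)c1c(OCc2ccc(OC)c(CCC(C)=C)c2)c(CC=C(C)C)c(O[Si](C(C)C)(C(C)C)C(C)C)cc1O[Si](C(C)C)(C(C)C)C(C)C
F6 | step 4 | 1-[2-hydroxy-4,6-bis(triisopropylsilyloxy)phenyl]ethanone | CC(=O)c1c(O)cc(O[Si](C(C)C)(C(C)C)C(C)C)cc1O[Si](C(C)C)(C(C)C)C(C)C
F7 | step 4 | 1-[2-(3-methylbut-2-enyloxy)-4,6-bis(triisopropylsilyloxy)phenyl]ethanone | CC(=O)c1c(OCC=C(C)C)cc(O[Si](C(C)C)(C(C)C)C(C)C)cc1O[Si](C(C)C)(C(C)C)C(C)C
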